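(The earlier runs and the new flask stem from a simulated flask from invented constants; scatter was added.)

What constant can be drawn from the earlier runs, when no rate constant is told?

| flask | first end groups | solid second end groups | remark | time |
|---|---|---|---|---|
| teal | 0.050 M | 0.025 M | run made earlier |  |
| amber | 0.050 M | 0.038 M | run made earlier |  |
| grey | 0.075 M | 0.050 M | run made earlier |  |
| flask | 0.050 M | 0.0500 M |  | 25 h |

- teal (time / h: links / %, rings / %): 2.00: 4.5, 45.9; 5.00: 4.5, 43.9; 10.0: 4.8, 45.5; 15.0: 3.9, 46.1
- amber (time / h: links / %, rings / %): 2.00: 10.5, 65.3; 5.00: 10.0, 64.6; 10.0: 10.6, 65.1; 15.0: 10.6, 64.7
- grey (time / h: links / %, rings / %): 4.00: 5.6, 63.5; 8.00: 5.9, 61.7; 12.0: 5.6, 62.7; 15.0: 3.9, 62.3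

(readings scatter by 1 percentage point)

- at the start none of the solid second end groups is in solution
- a reading or a percentage of links counts all its forms, free or not
- the reaction counts as stopped when no species that holds the first end groups changes by six tenths of a point or more over the second half of the time

* at 25 h, what has stopped the reaction, if anything has (for what has run out or reacted, a solid counts together with what of it has only dissolved) (all of the first end groups has reacted / it is still moving)
* links at 25 h, in percent of the first end groups charged
* rings at 25 h, in percent of the first end groups charged

What stopped those runs? Links and rings stand flat, within their scatter, from the first sample. In the amber run they sum to 75.8% at 2.00 h, against a solid charge of 76.0% of the first end groups. So I read the solid as the limiting reagent. The grey run, charged with 0.050 M of solid, was flat by 4.00 h, which is less than the flask's 25 h.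

And what moves the link share? Amber reads links 10.6% at 10.0 h with 12.0 mM of first end groups left by the charges, teal 4.8% with 25.0 mM left. So I try, as a working reading, rings as first order in free first end groups and links as zero order. While the amount left stays large against it, links formed are then a fixed amount times the logarithm of start over left. Teal gives 3.19 mM, amber 3.65 mM, grey 3.58 mM, on average 3.48 mM. This is the crossover amount, κ, on this reading the free first end groups at which links and rings form equally fast.

But the flask charges 0.050 M against 0.0500 M of solid, so the amount left goes to zero. Does the logarithm not run away? Not once the crossover amount is added to both amounts: links = κ ln((κ + start)/(κ + left)). That gives me links 19.0% and rings 81.0%.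

Where is that weakest? By the charges, no run went below 12.0 mM left, and by my reckoning about half of these links form below it.

The forecast says all of the first end groups has reacted, with links 21% and rings 79%: “All three runs fit κ ≈ 0.004 M”. Its links stand above mine.

The flask at 25 h: all of the first end groups has reacted, links 17.8%, rings 82.2%.

    first end groups + second end groups → links (k = 0.670 L mol⁻¹ min⁻¹)
    first end groups + second end groups → rings, rate k2*[first end groups] as long as [second end groups] is above zero (k = 0.0220 min⁻¹)
    first end groups + links ⇌ idle adduct, settled at all times (K = 28.0 L mol⁻¹)
    solid second end groups ⇌ second end groups, rate k4*(cs4 - [second end groups]) while solid is left; crystals form when [second end groups] > cs4 (solubility = 36.0 mM, k = 0.0430 min⁻¹)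

The crossover amount of 3.48 mM put 19.0% on this flask, 1.2 percentage points above its links. In the equations both steps carry first end groups to the first power, so this amount stands as a number fitted to the runs. The neighbour charged with 0.12 M of solid, 2.40 equiv, keeps the same first end groups and ends with 0% of them unbound, so the same reckoning gives it the same 19.0%. It stores links 25.4% and rings 74.6%, which is 6.4 points more links than reckoned, with 58% of its charged solid second end groups still there, solid or dissolved.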